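**Plan**
- Cuts (numbering C1 = lactone C=O to C24 = propenyl CH3): C13–C14 (Suzuki–Miyaura), C7–C8 (Stille), lactone C2=C3 (ring-closing metathesis) and, in the tetrahydropyran, O–C17 together with C18–C19.
- Enabling feature: ring atoms O, C21, C20, C19 form a β-oxy aldehyde unit, and C17 with its C18 methylene is a methyl ketone at a lower oxidation level. The 4-hydroxytetrahydropyran ring (O, C17–C21) is therefore a reduced aldol adduct that one Lewis acid can assemble, close and reduce.
- Forward order: aldehyde 6 and enol silane 10 give tetrahydropyran 13 in one reductive annulation, then vinyl iodide 17. The lactone ring arises by metathesis (30); 24 + 30 give 31; 17 + 31 give 32, which is desilylated to the target.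
- Stereochemistry: C20/C21 from an auxiliary syn-aldol; C19 (Felkin–Anh) and C17 (axial hydride) relayed from them in the key step; C16 bought (glycerate); C10 by auxiliary alkylation; C5 by catalytic allylation. Alkene geometry comes from Takai, carboalumination and Stork–Zhao steps and stereoretentive couplings.

Key step: step 8

Assumption: the SMILES is read as 5S,10R,16S,17R,19S,20R,21R with 6E,8Z,12E,14E,22E alkenes, and the route is built for exactly this stereoisomer.

**Route**

Step 1
Reactants: 1 (S)-4-benzyl-3-propionyloxazolidin-2-one; 2 (E)-but-2-enal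
Product: 3 (S)-4-benzyl-3-[(2S,3R,E)-3-hydroxy-2-methylhex-4-enoyl]oxazolidin-2-one
Conditions: Bu2BOTf, iPr2NEt, CH2Cl2, −78 to 0 °C; then pH 7 buffer, MeOH, H2O2, 0 °C
Reagents that add atoms: none
Why: Evans syn-aldol through the Z-boron enolate and a Zimmerman–Traxler chair, in which the (S)-benzyl auxiliary should set C20 and C21 together (2S,3R) by 1,2-addition to the enal.

Step 2
Reactants: 3 (S)-4-benzyl-3-[(2S,3R,E)-3-hydroxy-2-methylhex-4-enoyl]oxazolidin-2-one
Product: 4 (2S,3R,E)-3-hydroxy-N-methoxy-N,2-dimethylhex-4-enamide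
Conditions: MeNH(OMe)·HCl, AlMe3, CH2Cl2, −20 to 0 °C
Reagents that add atoms: N,O-dimethylhydroxylamine hydrochloride, CNOC.Cl
Why: Weinreb transamidation by the aluminium amide, assisted by the free β-hydroxyl, should release the auxiliary without epimerising C20.

Step 3
Reactants: 4 (2S,3R,E)-3-hydroxy-N-methoxy-N,2-dimethylhex-4-enamide
Product: 5 (2S,3R,E)-N-methoxy-N,2-dimethyl-3-(triethylsilyloxy)hex-4-enamide
Conditions: Et3SiCl, imidazole, DMF, 0 to 25 °C
Reagents that add atoms: chlorotriethylsilane, CC[Si](Cl)(CC)CC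
Why: Standard silyl ether formation; the triethylsilyl group is non-chelating for step 8 and labile enough to leave there.

Step 4
Reactants: 5 (2S,3R,E)-N-methoxy-N,2-dimethyl-3-(triethylsilyloxy)hex-4-enamide
Product: 6 (2S,3R,E)-2-methyl-3-(triethylsilyloxy)hex-4-enal
Conditions: iBu2AlH, THF, −78 °C; aq. potassium sodium tartrate
Reagents that add atoms: none
Why: Hydride reduction of a Weinreb amide stops at the chelated tetrahedral intermediate, so the aldehyde should form without over-reduction or epimerisation.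

Step 5
Reactants: 7 methyl (S)-2,2-dimethyl-1,3-dioxolane-4-carboxylate
Product: 8 (S)-N-methoxy-N,2,2-trimethyl-1,3-dioxolane-4-carboxamide
Conditions: MeNH(OMe)·HCl, iPrMgCl, THF, −20 to 0 °C
Reagents that add atoms: N,O-dimethylhydroxylamine hydrochloride, CNOC.Cl
Why: Weinreb amide formation from an ester with the magnesium amide, mild enough to keep the α-oxygenated stereocentre (future C16).

Step 6
Reactants: 8 (S)-N-methoxy-N,2,2-trimethyl-1,3-dioxolane-4-carboxamide
Product: 9 (S)-1-(2,2-dimethyl-1,3-dioxolan-4-yl)ethan-1-one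
Conditions: MeMgBr, THF, 0 °C
Reagents that add atoms: methylmagnesium bromide, C[Mg]Br
Why: Grignard addition to a Weinreb amide should stop at the methyl ketone, whose methyl group becomes C18.

Step 7
Reactants: 9 (S)-1-(2,2-dimethyl-1,3-dioxolan-4-yl)ethan-1-one
Product: 10 (S)-2,2-dimethyl-4-[1-(trimethylsilyloxy)ethenyl]-1,3-dioxolane
Conditions: LiN(iPr)2, Me3SiCl, THF, −78 °C (in situ trap); non-aqueous work-up
Reagents that add atoms: chlorotrimethylsilane, C[Si](C)(C)Cl
Why: Kinetic deprotonation of the unhindered methyl group with internal silyl trapping should give the terminal enol silane and leave the ring C–H (C16) untouched.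

Step 8
Reactants: 6 (2S,3R,E)-2-methyl-3-(triethylsilyloxy)hex-4-enal; 10 (S)-2,2-dimethyl-4-[1-(trimethylsilyloxy)ethenyl]-1,3-dioxolane
Product: 13 (2R,3R,4S,6R)-6-[(S)-2,2-dimethyl-1,3-dioxolan-4-yl]-3-methyl-2-[(E)-prop-1-enyl]oxan-4-ol, via β-hydroxy ketone 11 (not isolated), via cyclic hemiketal 12 (not isolated)
Conditions: BF3·OEt2 (1.2 equiv), CH2Cl2, −78 °C; then Et3SiH (5 equiv), BF3·OEt2 (2 equiv), −78 to −40 °C; aq. NaHCO3
Reagents that add atoms: none
Why: Proposed new method: BF3 activates aldehyde 6 and enol silane 10 adds in an open Mukaiyama aldol transition state to form C18–C19; the boron-bound β-oxy ketone 11 is then attacked at C17 by the C21 silyl ether oxygen, which loses its silyl group to give 12 (as its boron or silyl ketal), and BF3 ionises this to the ring oxocarbenium ion that Et3SiH reduces. The closest known reaction types are the Felkin-selective Mukaiyama aldol of β-silyloxy aldehydes, the reductive etherification of δ-silyloxy ketones and the Et3SiH/BF3·OEt2 reduction of hemiketals bearing an α-dioxolane (C-glycoside type); running them as one cationic cascade is new and is reasoned to work because every stage uses the same Lewis acid and each intermediate is the substrate of the next. The tetrahydropyran (O, C17–C21) closes by 6-exo-trig attack of oxygen on the activated C17 carbonyl. C19 (S) is set by Felkin–Anh control from the C20 methyl group (nucleophile anti to the C21 chain, giving the all-syn C19–C21 triad), and C17 (R) by axial hydride delivery to the half-chair oxocarbenium ion with the propenyl group equatorial, which places the C16 chain equatorial and 2,6-cis. The step needs Felkin over 1,3-anti induction, secured by the non-chelating silyl ether and BF3, and aldol before reduction, secured by adding Et3SiH only after the aldehyde is consumed at −78 °C.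

Step 9
Reactants: 13 (2R,3R,4S,6R)-6-[(S)-2,2-dimethyl-1,3-dioxolan-4-yl]-3-methyl-2-[(E)-prop-1-enyl]oxan-4-ol
Product: 14 (S)-1-[(2R,4S,5R,6R)-4-hydroxy-5-methyl-6-[(E)-prop-1-enyl]oxan-2-yl]ethane-1,2-diol
Conditions: AcOH/H2O/THF (3:1:1), 40 °C
Reagents that add atoms: none
Why: Acid hydrolysis of the isopropylidene ketal, which the ring ether and the propenyl group should tolerate.

Step 10
Reactants: 14 (S)-1-[(2R,4S,5R,6R)-4-hydroxy-5-methyl-6-[(E)-prop-1-enyl]oxan-2-yl]ethane-1,2-diol
Product: 15 tris(triethylsilyl) ether of 14 (O15, O16 and O19 silylated)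
Conditions: Et3SiOTf, 2,6-lutidine, CH2Cl2, −78 to 0 °C
Reagents that add atoms: triethylsilyl trifluoromethanesulfonate, CC[Si](CC)(CC)OS(=O)(=O)C(F)(F)F
Why: Exhaustive silylation with the silyl triflate should also cover the hindered axial C19 hydroxyl.

Step 11
Reactants: 15 tris(triethylsilyl) ether of 14
Product: 16 C15 aldehyde, (R)-2-(triethylsilyloxy)-2-[tetrahydropyran-2-yl]acetaldehyde with O16 and O19 as triethylsilyl ethers and ring stereocentres as in 14
Conditions: (COCl)2, DMSO, CH2Cl2, −78 to −35 °C; then iPr2NEt, −78 to 0 °C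
Reagents that add atoms: none
Why: Swern conditions cleave and oxidise a primary triethylsilyl ether in one operation while secondary ones persist, and the low temperature and hindered amine should protect C16 from epimerisation.

Step 12
Reactants: 16 C15 aldehyde
Product: 17 (E)-vinyl iodide of the C14–C24 fragment (C14 iodide, O16 and O19 triethylsilyl ethers)
Conditions: CrCl2, CHI3, THF/1,4-dioxane, 0 to 25 °C
Reagents that add atoms: iodoform, IC(I)I
Why: Takai olefination through a geminal dichromium reagent should give the E-vinyl iodide under non-basic conditions that keep C16 intact.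

Step 13
Reactants: 1 (S)-4-benzyl-3-propionyloxazolidin-2-one; 18 3-bromoprop-1-yne
Product: 19 (S)-4-benzyl-3-[(R)-2-methylpent-4-ynoyl]oxazolidin-2-one
Conditions: NaN(SiMe3)2, THF, −78 °C; then 18, −78 to −40 °C
Reagents that add atoms: none
Why: Evans alkylation of the chelated Z-sodium enolate anti to the benzyl group should set C10 as R.

Step 14
Reactants: 19 (S)-4-benzyl-3-[(R)-2-methylpent-4-ynoyl]oxazolidin-2-one
Product: 20 (R)-2-methylpent-4-yn-1-ol
Conditions: LiBH4, MeOH (1 equiv), Et2O, 0 °C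
Reagents that add atoms: none
Why: Reductive cleavage of the imide by borohydride attack at the exocyclic carbonyl releases the alcohol and the auxiliary.

Step 15
Reactants: 20 (R)-2-methylpent-4-yn-1-ol
Product: 21 (R,E)-5-iodo-2,4-dimethylpent-4-en-1-ol
Conditions: AlMe3, Cp2ZrCl2 (0.3 equiv), CH2Cl2, 0 to 25 °C; then I2, THF, −30 to 0 °C
Reagents that add atoms: trimethylaluminium, C[Al](C)C; iodine, II
Why: Negishi zirconium-catalysed carboalumination adds methyl and aluminium syn across the alkyne with aluminium at the terminus, and iodinolysis with retention should give the E-iodide (C12 methyl, C13 iodide).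

Step 16
Reactants: 21 (R,E)-5-iodo-2,4-dimethylpent-4-en-1-ol
Product: 22 (R,E)-2,4-dimethyl-5-(4,4,5,5-tetramethyl-1,3,2-dioxaborolan-2-yl)pent-4-en-1-ol
Conditions: B2pin2, PdCl2(PPh3)2 (3 mol%), PPh3, KOPh, toluene, 50 °C
Reagents that add atoms: bis(pinacolato)diboron, CC1(C)OB(OC1(C)C)B1OC(C)(C)C(C)(C)O1
Why: Miyaura borylation proceeds with retention of alkene geometry, and the weak phenoxide base should prevent onward Suzuki coupling of the product.

Step 17
Reactants: 22 (R,E)-2,4-dimethyl-5-(4,4,5,5-tetramethyl-1,3,2-dioxaborolan-2-yl)pent-4-en-1-ol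
Product: 23 (R,E)-2,4-dimethyl-5-(4,4,5,5-tetramethyl-1,3,2-dioxaborolan-2-yl)pent-4-enal
Conditions: Dess–Martin periodinane, NaHCO3, CH2Cl2, 0 to 25 °C
Reagents that add atoms: none
Why: Buffered Dess–Martin oxidation should give the α-chiral aldehyde without epimerising C10 or touching the boronate.

Step 18
Reactants: 23 (R,E)-2,4-dimethyl-5-(4,4,5,5-tetramethyl-1,3,2-dioxaborolan-2-yl)pent-4-enal
Product: 24 2-[(1E,4R,5Z)-6-iodo-2,4-dimethylhepta-1,5-dien-1-yl]-4,4,5,5-tetramethyl-1,3,2-dioxaborolane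
Conditions: [Ph3PEt]I, n-BuLi, THF, 25 °C; I2, −78 °C; NaN(SiMe3)2, −20 °C; then 23, −78 to −20 °C
Reagents that add atoms: ethyltriphenylphosphonium iodide, CC[P+](c1ccccc1)(c1ccccc1)c1ccccc1.[I-]; iodine, II
Why: Stork–Zhao olefination with the α-iodo ylide should give the Z-α-iodoalkene (C8 iodide cis to C10) under kinetic Wittig control, at a temperature low enough to spare C10.

Step 19
Reactants: 25 prop-2-yn-1-ol
Product: 26 (E)-3-(tributylstannyl)prop-2-en-1-ol
Conditions: Bu3SnH, AIBN (cat.), 80 °C, neat; E isomer separated by chromatography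
Reagents that add atoms: tributyltin hydride, CCCC[SnH](CCCC)CCCC
Why: Radical hydrostannation places tin at the terminus, and reversible stannyl radical addition should favour the E isomer.

Step 20
Reactants: 26 (E)-3-(tributylstannyl)prop-2-en-1-ol
Product: 27 (E)-3-(tributylstannyl)prop-2-enal
Conditions: MnO2, CH2Cl2, 25 °C
Reagents that add atoms: none
Why: Allylic oxidation with MnO2 is neutral and should leave the vinylstannane and its geometry untouched.

Step 21
Reactants: 27 (E)-3-(tributylstannyl)prop-2-enal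
Product: 28 (S,E)-1-(tributylstannyl)hexa-1,5-dien-3-ol
Conditions: (S)-BINOL (20 mol%), Ti(OiPr)4 (10 mol%), 4 Å molecular sieves, CH2Cl2; allylSnBu3, −20 °C
Reagents that add atoms: allyltributylstannane, C=CC[Sn](CCCC)(CCCC)CCCC
Why: Keck asymmetric allylation, in which the BINOL–titanium Lewis acid exposes one aldehyde face to the allylstannane; the (S)-ligand should give the (S)-carbinol (C5) with conjugated aldehydes.

Step 22
Reactants: 28 (S,E)-1-(tributylstannyl)hexa-1,5-dien-3-ol
Product: 29 (S,E)-1-(tributylstannyl)hexa-1,5-dien-3-yl acrylate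
Conditions: acryloyl chloride, iPr2NEt, DMAP (cat.), CH2Cl2, 0 °C
Reagents that add atoms: acryloyl chloride, C=CC(=O)Cl
Why: Simple O-acylation installs C1–C3 of the lactone.

Step 23
Reactants: 29 (S,E)-1-(tributylstannyl)hexa-1,5-dien-3-yl acrylate
Product: 30 (S)-6-[(E)-2-(tributylstannyl)ethenyl]-5,6-dihydro-2H-pyran-2-one
Conditions: second-generation Grubbs catalyst RuCl2(=CHPh)(PCy3)(H2IMes) (5 mol%), CH2Cl2, 40 °C
Reagents that add atoms: none
Why: Ring-closing metathesis between the terminal allyl alkene and the acrylate should close the six-membered lactone, while the bulky disubstituted vinylstannane stays out of the catalytic cycle.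

Step 24
Reactants: 24 2-[(1E,4R,5Z)-6-iodo-2,4-dimethylhepta-1,5-dien-1-yl]-4,4,5,5-tetramethyl-1,3,2-dioxaborolane; 30 (S)-6-[(E)-2-(tributylstannyl)ethenyl]-5,6-dihydro-2H-pyran-2-one
Product: 31 (S)-6-[(1E,3Z,5R,7E)-3,5,7-trimethyl-8-(4,4,5,5-tetramethyl-1,3,2-dioxaborolan-2-yl)octa-1,3,7-trien-1-yl]-5,6-dihydro-2H-pyran-2-one
Conditions: Pd2(dba)3 (5 mol%), AsPh3 (20 mol%), NMP, 25 to 40 °C
Reagents that add atoms: none
Why: Stille coupling forms C7–C8 with retention at both alkenes (6E,8Z), and the base-free, fluoride-free conditions should leave the alkenylboronate untouched.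

Step 25
Reactants: 17 (E)-vinyl iodide of the C14–C24 fragment; 31 (S)-6-[(1E,3Z,5R,7E)-3,5,7-trimethyl-8-(4,4,5,5-tetramethyl-1,3,2-dioxaborolan-2-yl)octa-1,3,7-trien-1-yl]-5,6-dihydro-2H-pyran-2-one
Product: 32 16,19-bis(O-triethylsilyl) derivative of the target
Conditions: Pd(PPh3)4 (10 mol%), TlOEt, THF/H2O (3:1), 25 °C
Reagents that add atoms: none
Why: Suzuki–Miyaura coupling forms C13–C14 with retention (12E,14E), and thallium-accelerated transmetalation at room temperature should spare the lactone and the polyene.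

Step 26
Reactants: 32 16,19-bis(O-triethylsilyl) derivative of the target
Product: 33 target, (S)-6-[(1E,3Z,5R,7E,9E,11S)-11-hydroxy-11-[(2R,4S,5R,6R)-4-hydroxy-5-methyl-6-[(E)-prop-1-enyl]oxan-2-yl]-3,5,7-trimethylundeca-1,3,7,9-tetraenyl]-5,6-dihydro-2H-pyran-2-one
Conditions: HF·pyridine, pyridine, THF, 0 to 25 °C
Reagents that add atoms: none
Why: Buffered fluoride desilylation should free both secondary alcohols without ionising the dienylic C16–O bond or opening the lactone.

**Compound list**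

1 | (S)-4-benzyl-3-propionyloxazolidin-2-one | CCC(=O)N1[C@@H](Cc2ccccc2)COC1=O | starting material
2 | (E)-but-2-enal | C/C=C/C=O | starting material
3 | (S)-4-benzyl-3-[(2S,3R,E)-3-hydroxy-2-methylhex-4-enoyl]oxazolidin-2-one | C/C=C/[C@@H](O)[C@H](C)C(=O)N1[C@@H](Cc2ccccc2)COC1=O | intermediate
4 | (2S,3R,E)-3-hydroxy-N-methoxy-N,2-dimethylhex-4-enamide | C/C=C/[C@@H](O)[C@H](C)C(=O)N(C)OC | intermediate
5 | (2S,3R,E)-N-methoxy-N,2-dimethyl-3-(triethylsilyloxy)hex-4-enamide | C/C=C/[C@@H](O[Si](CC)(CC)CC)[C@H](C)C(=O)N(C)OC | intermediate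
6 | (2S,3R,E)-2-methyl-3-(triethylsilyloxy)hex-4-enal | C/C=C/[C@@H](O[Si](CC)(CC)CC)[C@H](C)C=O | intermediate
7 | methyl (S)-2,2-dimethyl-1,3-dioxolane-4-carboxylate | COC(=O)[C@H]1OC(C)(C)OC1 | starting material
8 | (S)-N-methoxy-N,2,2-trimethyl-1,3-dioxolane-4-carboxamide | CON(C)C(=O)[C@H]1OC(C)(C)OC1 | intermediate
9 | (S)-1-(2,2-dimethyl-1,3-dioxolan-4-yl)ethan-1-one | CC(=O)[C@H]1OC(C)(C)OC1 | intermediate
10 | (S)-2,2-dimethyl-4-[1-(trimethylsilyloxy)ethenyl]-1,3-dioxolane | C=C(O[Si](C)(C)C)[C@H]1OC(C)(C)OC1 | intermediate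
11 | (3S,4R,5R,E)-1-[(S)-2,2-dimethyl-1,3-dioxolan-4-yl]-3-hydroxy-4-methyl-5-(triethylsilyloxy)oct-6-en-1-one (boron-bound in the flask) | C/C=C/[C@@H](O[Si](CC)(CC)CC)[C@H](C)[C@@H](O)CC(=O)[C@H]1OC(C)(C)OC1 | intermediate
12 | cyclic hemiketal, 2-[(S)-2,2-dimethyl-1,3-dioxolan-4-yl]-5-methyl-6-[(E)-prop-1-enyl]oxane-2,4-diol, anomeric mixture, other centres as in 13 | C/C=C/[C@H]1OC(O)([C@H]2OC(C)(C)OC2)C[C@H](O)[C@H]1C | intermediate
13 | (2R,3R,4S,6R)-6-[(S)-2,2-dimethyl-1,3-dioxolan-4-yl]-3-methyl-2-[(E)-prop-1-enyl]oxan-4-ol | C/C=C/[C@H]1O[C@@H]([C@H]2OC(C)(C)OC2)C[C@H](O)[C@H]1C | intermediate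
14 | (S)-1-[(2R,4S,5R,6R)-4-hydroxy-5-methyl-6-[(E)-prop-1-enyl]oxan-2-yl]ethane-1,2-diol | C/C=C/[C@H]1O[C@@H]([C@@H](O)CO)C[C@H](O)[C@H]1C | intermediate
15 | tris(triethylsilyl) ether of 14 | C/C=C/[C@H]1O[C@@H]([C@@H](O[Si](CC)(CC)CC)CO[Si](CC)(CC)CC)C[C@H](O[Si](CC)(CC)CC)[C@H]1C | intermediate
16 | C15 aldehyde with O16 and O19 triethylsilyl ethers, stereocentres as in 14 | C/C=C/[C@H]1O[C@@H]([C@@H](O[Si](CC)(CC)CC)C=O)C[C@H](O[Si](CC)(CC)CC)[C@H]1C | intermediate
17 | (E)-vinyl iodide of the C14–C24 fragment, O16 and O19 triethylsilyl ethers | C/C=C/[C@H]1O[C@@H]([C@@H](O[Si](CC)(CC)CC)/C=C/I)C[C@H](O[Si](CC)(CC)CC)[C@H]1C | intermediate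
18 | 3-bromoprop-1-yne | C#CCBr | starting material
19 | (S)-4-benzyl-3-[(R)-2-methylpent-4-ynoyl]oxazolidin-2-one | C#CC[C@@H](C)C(=O)N1[C@@H](Cc2ccccc2)COC1=O | intermediate
20 | (R)-2-methylpent-4-yn-1-ol | C#CC[C@@H](C)CO | intermediate
21 | (R,E)-5-iodo-2,4-dimethylpent-4-en-1-ol | I/C=C(\C)C[C@@H](C)CO | intermediate
22 | (R,E)-2,4-dimethyl-5-(4,4,5,5-tetramethyl-1,3,2-dioxaborolan-2-yl)pent-4-en-1-ol | CC1(C)OB(/C=C(\C)C[C@@H](C)CO)OC1(C)C | intermediate
23 | (R,E)-2,4-dimethyl-5-(4,4,5,5-tetramethyl-1,3,2-dioxaborolan-2-yl)pent-4-enal | CC1(C)OB(/C=C(\C)C[C@@H](C)C=O)OC1(C)C | intermediate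
24 | 2-[(1E,4R,5Z)-6-iodo-2,4-dimethylhepta-1,5-dien-1-yl]-4,4,5,5-tetramethyl-1,3,2-dioxaborolane | CC1(C)OB(/C=C(\C)C[C@@H](C)/C=C(C)\I)OC1(C)C | intermediate
25 | prop-2-yn-1-ol | C#CCO | starting material
26 | (E)-3-(tributylstannyl)prop-2-en-1-ol | CCCC[Sn](CCCC)(CCCC)/C=C/CO | intermediate
27 | (E)-3-(tributylstannyl)prop-2-enal | CCCC[Sn](CCCC)(CCCC)/C=C/C=O | intermediate
28 | (S,E)-1-(tributylstannyl)hexa-1,5-dien-3-ol | CCCC[Sn](CCCC)(CCCC)/C=C/[C@@H](O)CC=C | intermediate
29 | (S,E)-1-(tributylstannyl)hexa-1,5-dien-3-yl acrylate | CCCC[Sn](CCCC)(CCCC)/C=C/[C@@H](OC(=O)C=C)CC=C | intermediate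
30 | (S)-6-[(E)-2-(tributylstannyl)ethenyl]-5,6-dihydro-2H-pyran-2-one | CCCC[Sn](CCCC)(CCCC)/C=C/[C@@H]1CC=CC(=O)O1 | intermediate
31 | (S)-6-[(1E,3Z,5R,7E)-3,5,7-trimethyl-8-(4,4,5,5-tetramethyl-1,3,2-dioxaborolan-2-yl)octa-1,3,7-trien-1-yl]-5,6-dihydro-2H-pyran-2-one | CC1(C)OB(/C=C(\C)C[C@@H](C)/C=C(C)\C=C\[C@@H]2CC=CC(=O)O2)OC1(C)C | intermediate
32 | 16,19-bis(O-triethylsilyl) derivative of the target | C/C=C/[C@H]1O[C@@H]([C@@H](O[Si](CC)(CC)CC)/C=C/C=C(\C)C[C@@H](C)/C=C(C)\C=C\[C@@H]2CC=CC(=O)O2)C[C@H](O[Si](CC)(CC)CC)[C@H]1C | intermediate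
33 | (S)-6-[(1E,3Z,5R,7E,9E,11S)-11-hydroxy-11-[(2R,4S,5R,6R)-4-hydroxy-5-methyl-6-[(E)-prop-1-enyl]oxan-2-yl]-3,5,7-trimethylundeca-1,3,7,9-tetraenyl]-5,6-dihydro-2H-pyran-2-one | C/C=C/[C@H]1O[C@@H]([C@@H](O)/C=C/C=C(\C)C[C@@H](C)/C=C(C)\C=C\[C@@H]2CC=CC(=O)O2)C[C@H](O)[C@H]1C | target

**Step count and risks**

Total steps: 26. Longest linear sequence: 11 steps (1–4, 8–12, 25, 26).

Step 8 (proposed new method). What may go wrong: the silyl ether oxygen may engage the ketone too slowly, so that the boron-bound β-hydroxy ketone is reduced or dehydrated before ring closure; Felkin selectivity may erode with the small enol silane; the Lewis acid may open the dioxolane. The fallback uses only known chemistry and builds the ring differently; it sets out from aldehyde 6 and comes back at triol 14. A vinylogous Mukaiyama aldol of 6 with 1-methoxy-1-(tert-butyldimethylsilyloxy)buta-1,3-diene and B(C6F5)3 should give the Felkin δ-hydroxy dienoate F1. Reduction with iBu2AlH gives the allylic alcohol F2. Sharpless asymmetric epoxidation with L-(+)-diethyl tartrate, Ti(OiPr)4 and tert-butyl hydroperoxide gives the (16S,17S)-epoxy alcohol F3. HF·pyridine frees the C21 hydroxyl, and camphorsulfonic acid then drives 6-exo opening of the epoxide with inversion at C17 to give 14. In this variant C16 is set by the epoxidation instead of being bought, and steps 5–7 and 9 fall away.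

Step 18. What may go wrong: the basic ylide may epimerise C10; the α-iodo ylide may decompose and leave the aldehyde unconverted; the boronate may be attacked by the ylide or the amide base. The fallback sets out from aldehyde 23 and comes back at 31. Neutral dibromo-olefination (CBr4, PPh3, Zn) gives the 1,1-dibromoalkene F4. Palladium-catalysed trans-selective monomethylation (MeZnCl, PdCl2(DPEphos), THF) replaces the bromide trans to the chain and gives the Z-bromoalkene F5. Stille coupling of F5 with 30 at 50–60 °C then gives 31.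

Step 25. What may go wrong: ethoxide or hydroxide may open or add to the unsaturated lactone during the aqueous coupling; the trisubstituted alkenylboronate may protodeboronate; the 8Z alkene may isomerise under palladium. The fallback changes the order of union so that the lactone arrives last; it sets out from 17 and 22 and comes back at 32. Suzuki–Miyaura coupling of 17 with 22 under the step 25 conditions gives the dienol F6. Dess–Martin oxidation gives the aldehyde F7. Stork–Zhao olefination gives the Z-vinyl iodide F8. Stille coupling of F8 with 30 under the step 24 conditions gives 32.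

Further compounds
F1 | step 8 | methyl (2E,5S,6R,7R,8E)-5-hydroxy-6-methyl-7-(triethylsilyloxy)deca-2,8-dienoate | C/C=C/[C@@H](O[Si](CC)(CC)CC)[C@H](C)[C@@H](O)C/C=C/C(=O)OC
F2 | step 8 | (2E,5S,6R,7R,8E)-6-methyl-7-(triethylsilyloxy)deca-2,8-diene-1,5-diol | C/C=C/[C@@H](O[Si](CC)(CC)CC)[C@H](C)[C@@H](O)C/C=C/CO
F3 | step 8 | [(2S,3S)-3-[(2S,3R,4R,E)-2-hydroxy-3-methyl-4-(triethylsilyloxy)hept-5-enyl]oxiran-2-yl]methanol | C/C=C/[C@@H](O[Si](CC)(CC)CC)[C@H](C)[C@@H](O)C[C@@H]1O[C@H]1CO
F4 | step 18 | 2-[(1E,4R)-6,6-dibromo-2,4-dimethylhexa-1,5-dien-1-yl]-4,4,5,5-tetramethyl-1,3,2-dioxaborolane | CC1(C)OB(/C=C(\C)C[C@@H](C)C=C(Br)Br)OC1(C)C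
F5 | step 18 | 2-[(1E,4R,5Z)-6-bromo-2,4-dimethylhepta-1,5-dien-1-yl]-4,4,5,5-tetramethyl-1,3,2-dioxaborolane | CC1(C)OB(/C=C(\C)C[C@@H](C)/C=C(C)\Br)OC1(C)C
F6 | step 25 | C9 alcohol of the C9–C24 fragment, (12E,14E)-diene, O16 and O19 triethylsilyl ethers | C/C=C/[C@H]1O[C@@H]([C@@H](O[Si](CC)(CC)CC)/C=C/C=C(\C)C[C@@H](C)CO)C[C@H](O[Si](CC)(CC)CC)[C@H]1C
F7 | step 25 | C9 aldehyde of the C9–C24 fragment, O16 and O19 triethylsilyl ethers | C/C=C/[C@H]1O[C@@H]([C@@H](O[Si](CC)(CC)CC)/C=C/C=C(\C)C[C@@H](C)C=O)C[C@H](O[Si](CC)(CC)CC)[C@H]1C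
F8 | step 25 | (8Z)-C8 vinyl iodide of the C7–C24 fragment, O16 and O19 triethylsilyl ethers | C/C=C/[C@H]1O[C@@H]([C@@H](O[Si](CC)(CC)CC)/C=C/C=C(\C)C[C@@H](C)/C=C(C)\I)C[C@H](O[Si](CC)(CC)CC)[C@H]1C
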